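## The problem

The target is a linear diarylheptanoid, numbered here from C1 (the carbon bearing the 4-hydroxy-3-methoxyphenyl ring) to C7 (the benzylic CH2 of the 4-hydroxyphenyl ring). One oxygen bridges C1 and C5 to give an oxane, with hydroxyl groups at C3 in the ring and at C6 on the side chain. Four stereocentres have to be set, (1S,3R,5S,6R): aryl group and side chain are trans across the ring oxygen, the C3 hydroxyl is trans to the aryl group and cis to the side chain, and C5/C6 are erythro (anti). The 2,6-trans arrangement is the less stable one, so closures under thermodynamic or chair-like control (oxa-Michael, Prins, acid-catalysed etherification) tend to give the cis ring; trans has to be fixed kinetically and then kept. C6 can come from the chiral pool and direct C5 by 1,2-induction, but C1 lies across the oxygen from C5 and cannot be expected to follow the substrate, and C3 can only be controlled by the ring once it exists. C1 is the fragile point: it is a benzylic ether para to an oxygen substituent, which ionises under acid and, once the phenol is free, can open through a quinone methide under base, in both cases re-closing to the cis ring. The phenols therefore stay masked until a last, neutral step. The feature that opens the molecule is that C1 and C5 are both carbinol carbons joined only through oxygen: each can be set separately in an acyclic ether, C1 carrying a vinyl and C5 an allyl group, and the oxane then closes through the C2–C3 bond without touching either centre. The alkene left at C2=C3 is the handle for the C3 hydroxyl, but its two carbons differ only in their distance from the ring oxygen, so the reaction that brings in this oxygen must respond to exactly that difference.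

## Retrosynthesis

**Unmasking (19 from 18 from 17).** The two aryl O–benzyl bonds are cut last, by hydrogenolysis of 18, because this is neutral and the free para-hydroxybenzylic ether at C1 should never meet acid or base. The O–Si bond at C6 is cut one step earlier (17 to 18) with fluoride, while both phenols are still benzylated, so that no phenoxide is formed next to C1. The forward demand is that hydrogenolysis spares the benzylic C1–O ring bond; aryl benzyl ethers cleave much faster than a secondary dialkyl benzylic ether.

**The C3 oxygen (17 from 16 from 15).** The C3–H bond is cut first (ketone 16), then the C3=O bond back to the alkene 15. Direct hydroboration of 15 is not used: an allylic C–O bond directs boron to the alkene carbon next to it, here C2, so the wrong alcohol would prevail. Epoxidation followed by hydride opening fails for the mirror reason, since the nucleophile attacks C3 (remote from the oxygen-bearing carbon) and leaves the oxygen on C2. The same electronic bias helps when oxygen itself is the nucleophile: in a Wacker oxidation water attacks the metal-bound alkene at C3, giving ketone 16 with the regiochemistry fixed. Reduction of 16 then sets C3. The branched side chain should sit equatorial and the flat aryl group axial, and axial delivery of a small hydride gives the equatorial alcohol 17, trans to the aryl group and cis to the side chain. Ketone 16 can epimerise at C1 by retro-oxa-Michael opening, so it is reduced at once at low temperature.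

**Ring closure (15 from 14).** The C2=C3 bond is cut by ring-closing metathesis, leading back to the bis-allylic ether 14. Against closures that form a C–O bond of the ring, this cut has the advantage that neither C1 nor C5 takes part, so the trans relation cannot be lost or corrected towards cis during closure. The precursor is an acyclic ether with both alkenes terminal, and the product carries the alkene exactly where the C3 oxygen is needed. The forward reaction must favour cyclisation over oligomerisation and must not isomerise the C1 vinyl group.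

**The ether bond (14 from 7 and 11).** The C1–O bond is cut to the homoallylic alcohol 7 and the linear cinnamyl carbonate 11. An iridium–phosphoramidite catalyst is known to join copper alkoxides (here 13, made from 7 through 12) to such carbonates at the aryl-bearing terminus, with the catalyst deciding the configuration of the new centre whatever the chirality of the alkoxide. This is the only point where C1 is set, and it is set independently of C5. A tert-butyl carbonate is chosen so that the alkoxide does not attack the leaving group.

**The C5–C7 fragment (7 from 5 and 6; 5 from 4, 3, 2, 1).** The C4–C5 bond is cut to the α-silyloxy aldehyde 5 and allyltrimethylsilane 6. A non-chelating silyl ether with a monodentate Lewis acid gives the Felkin (anti) adduct, which is the erythro C5/C6 relation required. Triisopropylsilyl is preferred to smaller silyl groups because it resists O-to-O silyl shift in the alkoxides 12 and 13. Aldehyde 5 is traced through ester 4 and hydroxy ester 3 to hydroxy acid 2, obtained from D-tyrosine 1 by diazotisation with retention, so C6 comes from the chiral pool.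

**The aryl-allyl fragment (11 from 10, 9, 8).** Carbonate 11 comes from allylic alcohol 10, made by reduction of the doubly benzylated ester 9 of ferulic acid 8. The alkene geometry and the full C1–C3 unit are already present in 8.

## Roads not taken

Alternative 1: The chain is cut at C2–C3 and C3–C4, with C3 as a dithiane carbon. Lithiated silyl dithiane A4 opens the aryl oxirane A2 at its CH2 terminus, a solvent-triggered 1,4-Brook shift moves silicon to the C1 oxygen, and the new dithiane anion opens epoxide A3, giving A1 in one flask. The merits are real: three fragments are joined in one operation, C1, C5 and C6 come from enantiopure epoxides, and C3 arrives as a masked ketone next to a free C5 hydroxyl, so its regiochemistry is not in question and a 1,3-anti directed reduction can set it. In this respect the route is better than the chosen one, which has to find C3 on a nearly symmetrical alkene. The weak points lie after the key step. No ring is formed, and A1 has C1 in the configuration opposite to the target, so the oxane must be closed by displacement at the benzylic C1 with inversion, the centre that ionises most easily. The aryl sulfonate is there to damp this and must itself be removed later beside the labile benzylic ether. The dithiane has to be unmasked in the presence of two electron-rich rings, and A2 and A3 each need their own asymmetric synthesis. Against the better C3 control, the chosen plan sets a ring closure that touches no stereocentre and a shorter, protecting-group-lean sequence.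

Alternative 2: The cut is at C3–C4 and O–C5, through an isoxazoline. Nitrile oxide A6 adds to the terminal alkene of allylic ether A7, the C6 alkoxy group taking the inside position, to give A5 with erythro C5/C6; the isoxazoline oxygen later becomes the ring oxygen. The cycloaddition is reliable in regiochemistry, and N–O cleavage unmasks a C3 ketone beside the C5 hydroxyl, so here too C3 regiochemistry is settled by construction and a directed reduction is available; this is an advantage over the chosen plan. The weak points are that inside-alkoxy induction from a simple allylic ether is usually only moderate, that N–O cleavage must be done without touching benzyl ethers, and that A5, like A1, has C1 inverted relative to the target, so the same invertive benzylic etherification is needed to close the oxane. The chosen plan sets C5 by Felkin addition and C1 by a catalyst, both before a closure that cannot scramble them; it pays with a less certain C3.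

Alternative 3: The cut is at O–C5 with inversion. The free C1 hydroxyl of the trans-epoxy alcohol A9 attacks C5 under mild acid in a 6-exo opening and gives A8, releasing the C6 hydroxyl. This closure is stereospecific, forms the trans ring directly, and is carried out with the C3 oxygen already in place, so no late alkene functionalisation is needed; on C3 this road is better than the chosen one. Its cost is in the precursor: A9 needs C1 and C3 set and differentiated in a linear sequence, then a reagent-controlled epoxidation of an isolated trans alkene for C5 and C6, and the closure exposes a free, electron-rich benzylic alcohol to acid, which invites ionisation at C1 and a competing 7-endo path. The chosen plan is convergent, takes C6 from an amino acid and sets only C5 and C1 in the acyclic stage; it has to set against Alternative 3 the two extra steps and the uncertainty of putting oxygen on C3 after ring closure.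

Key step: step 10

Assumption: the (Sa,Sc,Sc) antipode of the ligand L, O,O′-(1,1′-binaphthalene-2,2′-diyl) N,N-bis(1-phenylethyl)phosphoramidite, is taken as the one that delivers the (S) ether at C1; if the facial preference of the catalyst is the opposite, the (Ra,Rc,Rc) antipode is used and nothing else changes.

## Route

Step 1
Reactants: 1 D-tyrosine
Product: 2 (2R)-2-hydroxy-3-(4-hydroxyphenyl)propanoic acid
Conditions: NaNO2, 1 M H2SO4, H2O, 0 °C to rt
Reagents that add atoms: water, O
Why: Diazotisation of the α-amino acid; the carboxylate displaces N2 to an α-lactone that water opens, two inversions giving net retention, so the (R) centre of 1 becomes C6 of the target.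

Step 2
Reactants: 2 (2R)-2-hydroxy-3-(4-hydroxyphenyl)propanoic acid
Product: 3 benzyl (2R)-3-[4-(benzyloxy)phenyl]-2-hydroxypropanoate
Conditions: BnBr, K2CO3, DMF, rt
Reagents that add atoms: benzyl bromide, BrCc1ccccc1
Why: Williamson-type O-alkylation; carbonate deprotonates only the carboxylic acid and the phenol, so both are benzylated while the secondary alcohol stays free and the stereocentre is untouched.

Step 3
Reactants: 3 benzyl (2R)-3-[4-(benzyloxy)phenyl]-2-hydroxypropanoate
Product: 4 benzyl (2R)-3-[4-(benzyloxy)phenyl]-2-[(triisopropylsilyl)oxy]propanoate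
Conditions: TIPSOTf, 2,6-lutidine, CH2Cl2, 0 °C to rt
Reagents that add atoms: triisopropylsilyl trifluoromethanesulfonate, CC(C)[Si](C(C)C)(C(C)C)OS(=O)(=O)C(F)(F)F
Why: Silylation of a secondary alcohol with a silyl triflate and a hindered base; the bulky silyl ether cannot chelate in step 5 and resists O-to-O silyl shift in the alkoxides of step 9.

Step 4
Reactants: 4 benzyl (2R)-3-[4-(benzyloxy)phenyl]-2-[(triisopropylsilyl)oxy]propanoate
Product: 5 (2R)-3-[4-(benzyloxy)phenyl]-2-[(triisopropylsilyl)oxy]propanal
Conditions: iBu2AlH, CH2Cl2, −78 °C; aq. potassium sodium tartrate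
Reagents that add atoms: none
Why: Partial reduction of an ester; the tetrahedral aluminium hemiacetal survives at −78 °C and releases the aldehyde on work-up, and the α-silyloxy aldehyde keeps its configuration if used at once.

Step 5
Reactants: 5 (2R)-3-[4-(benzyloxy)phenyl]-2-[(triisopropylsilyl)oxy]propanal; 6 allyltrimethylsilane
Product: 7 (4S,5R)-6-[4-(benzyloxy)phenyl]-5-[(triisopropylsilyl)oxy]hex-1-en-4-ol
Conditions: BF3·OEt2, CH2Cl2, −78 °C
Reagents that add atoms: none
Why: Hosomi–Sakurai allylation through an open transition state; with a non-chelating silyloxy group and monodentate BF3 the polar Felkin–Anh (Cornforth) arrangement sends the allyl group to the Si face of the aldehyde, giving the anti (erythro) alcohol, i.e. C5 (S) beside C6 (R).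

Step 6
Reactants: 8 ferulic acid
Product: 9 benzyl (2E)-3-[4-(benzyloxy)-3-methoxyphenyl]prop-2-enoate
Conditions: BnBr, K2CO3, DMF, 60 °C
Reagents that add atoms: benzyl bromide, BrCc1ccccc1
Why: Williamson-type O-alkylation of the carboxylate and the phenoxide in one operation; the E alkene is not affected.

Step 7
Reactants: 9 benzyl (2E)-3-[4-(benzyloxy)-3-methoxyphenyl]prop-2-enoate
Product: 10 (2E)-3-[4-(benzyloxy)-3-methoxyphenyl]prop-2-en-1-ol
Conditions: iBu2AlH (3 equiv), CH2Cl2, −78 to 0 °C
Reagents that add atoms: none
Why: 1,2-Reduction of a conjugated ester to the allylic alcohol with excess aluminium hydride; the alkene and the aryl benzyl ether are inert.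

Step 8
Reactants: 10 (2E)-3-[4-(benzyloxy)-3-methoxyphenyl]prop-2-en-1-ol
Product: 11 (2E)-3-[4-(benzyloxy)-3-methoxyphenyl]prop-2-en-1-yl tert-butyl carbonate
Conditions: Boc2O, Bu4NHSO4 (cat.), 30% aq. NaOH, CH2Cl2, 0 °C to rt
Reagents that add atoms: di-tert-butyl dicarbonate, CC(C)(C)OC(=O)OC(=O)OC(C)(C)C
Why: Phase-transfer O-acylation of the allylic alcohol; the tert-butyl carbonate is a leaving group that the alkoxide of step 9 cannot transesterify.

Step 9
Reactants: 7 (4S,5R)-6-[4-(benzyloxy)phenyl]-5-[(triisopropylsilyl)oxy]hex-1-en-4-ol; 11 (2E)-3-[4-(benzyloxy)-3-methoxyphenyl]prop-2-en-1-yl tert-butyl carbonate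
Product: 14 1-(benzyloxy)-4-[(1S)-1-({(4S,5R)-6-[4-(benzyloxy)phenyl]-5-[(triisopropylsilyl)oxy]hex-1-en-4-yl}oxy)prop-2-en-1-yl]-2-methoxybenzene, via lithium alkoxide ROLi 12 (not isolated), via copper alkoxide ROCu 13 (not isolated)
Conditions: 7, n-BuLi, THF, 0 °C; CuI, rt; then 11, [Ir(cod)Cl]2 (2 mol%), (Sa,Sc,Sc)-L (4 mol%), THF, rt
Reagents that add atoms: none
Why: Iridium-catalysed allylic etherification; the carbonate ionises to an allyliridium complex which the soft copper alkoxide attacks at the aryl-substituted terminus, giving the branched ether. The new C1 centre is set (S) by the phosphoramidite ligand and not by the alkoxide, as is established for chiral secondary alkoxides in this reaction.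

Step 10
Reactants: 14 1-(benzyloxy)-4-[(1S)-1-({(4S,5R)-6-[4-(benzyloxy)phenyl]-5-[(triisopropylsilyl)oxy]hex-1-en-4-yl}oxy)prop-2-en-1-yl]-2-methoxybenzene
Product: 15 (2S,6S)-6-[4-(benzyloxy)-3-methoxyphenyl]-2-{(1R)-2-[4-(benzyloxy)phenyl]-1-[(triisopropylsilyl)oxy]ethyl}-3,6-dihydro-2H-pyran
Conditions: second-generation Grubbs catalyst (H2IMes)(PCy3)Cl2Ru=CHPh (5 mol%), 1,4-benzoquinone (10 mol%), CH2Cl2 (0.005 M), 40 °C
Reagents that add atoms: none
Why: The ruthenium benzylidene first exchanges with the less hindered terminal alkene of the allyl arm by [2+2] cycloaddition and cycloreversion, placing a ruthenium alkylidene on C3. This alkylidene adds to the C1 vinyl group within the molecule, and collapse of the metallacyclobutane forms the C2=C3 bond and releases Ru=CH2; loss of ethene drives the reaction. The closest known reaction type is ring-closing metathesis of allyl homoallyl ethers to 3,6-dihydro-2H-pyrans, including branched ethers made by iridium-catalysed etherification. The six-membered ring closes by joining C2 to C3, the ring oxygen and both carbinol carbons being spectators, and the ring size enforces the cis alkene. No stereocentre is formed; C1 and C5 are carried over unchanged because no intermediate can epimerise under these neutral conditions, so the 2,6-trans relation of 14 becomes that of 15. The step needs cyclisation over intermolecular metathesis, which high dilution and the two branched ether carbons holding the alkene termini close together should secure. It also needs the C1 vinyl group not to migrate into an enol ether, which is secured by 1,4-benzoquinone as a scavenger of ruthenium hydrides and by the moderate temperature. The aryl benzyl ethers and the silyl ether do not interfere with the catalyst.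

Step 11
Reactants: 15 (2S,6S)-6-[4-(benzyloxy)-3-methoxyphenyl]-2-{(1R)-2-[4-(benzyloxy)phenyl]-1-[(triisopropylsilyl)oxy]ethyl}-3,6-dihydro-2H-pyran
Product: 16 (2S,6S)-2-[4-(benzyloxy)-3-methoxyphenyl]-6-{(1R)-2-[4-(benzyloxy)phenyl]-1-[(triisopropylsilyl)oxy]ethyl}oxan-4-one
Conditions: PdCl2 (20 mol%), CuCl, O2 (1 atm), DMF–H2O (7:1), 40 °C
Reagents that add atoms: water, O
Why: Wacker oxidation of an internal allylic ether; water attacks the alkene bound to divalent palladium at C3, the carbon remote from the electron-withdrawing C1–O bond, and β-hydride elimination gives the β-alkoxy ketone, as is the rule for internal allyl ethers. CuCl and O2 reoxidise the palladium, and no stereocentre takes part.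

Step 12
Reactants: 16 (2S,6S)-2-[4-(benzyloxy)-3-methoxyphenyl]-6-{(1R)-2-[4-(benzyloxy)phenyl]-1-[(triisopropylsilyl)oxy]ethyl}oxan-4-one
Product: 17 (2S,4R,6S)-2-[4-(benzyloxy)-3-methoxyphenyl]-6-{(1R)-2-[4-(benzyloxy)phenyl]-1-[(triisopropylsilyl)oxy]ethyl}oxan-4-ol
Conditions: NaBH4, MeOH–CH2Cl2, −40 °C
Reagents that add atoms: none
Why: Borohydride reduction of a 4-oxanone; the ketone should react through the chair with the branched side chain equatorial and the flat aryl group axial, and the small hydride adds along the axial path (torsional control) to give the equatorial alcohol, trans to the aryl group and cis to the side chain, i.e. (R) at C3. The low temperature and the absence of strong base keep the ring from opening by retro-oxa-Michael reaction.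

Step 13
Reactants: 17 (2S,4R,6S)-2-[4-(benzyloxy)-3-methoxyphenyl]-6-{(1R)-2-[4-(benzyloxy)phenyl]-1-[(triisopropylsilyl)oxy]ethyl}oxan-4-ol
Product: 18 (2S,4R,6S)-2-[4-(benzyloxy)-3-methoxyphenyl]-6-{(1R)-2-[4-(benzyloxy)phenyl]-1-hydroxyethyl}oxan-4-ol
Conditions: Bu4NF, THF, rt
Reagents that add atoms: none
Why: Fluoride cleavage of the Si–O bond; benzyl ethers and the ring ether are inert, and because both phenols are still benzylated no phenoxide can open the ring at C1.

Step 14
Reactants: 18 (2S,4R,6S)-2-[4-(benzyloxy)-3-methoxyphenyl]-6-{(1R)-2-[4-(benzyloxy)phenyl]-1-hydroxyethyl}oxan-4-ol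
Product: 19 (2S,4R,6S)-2-(4-hydroxy-3-methoxyphenyl)-6-[(1R)-1-hydroxy-2-(4-hydroxyphenyl)ethyl]oxan-4-ol
Conditions: H2 (1 atm), 10% Pd/C, EtOAc, rt
Reagents that add atoms: none
Why: Hydrogenolysis of the two aryl benzyl ethers under neutral conditions; aryl O–CH2Ph bonds cleave much faster than the secondary benzylic C1–O bond of the ring, and the reaction is stopped when 18 is consumed, so the acid- and base-sensitive product is released in the last operation.

## Compound list

1 | D-tyrosine | N[C@H](Cc1ccc(O)cc1)C(=O)O | starting material
2 | (2R)-2-hydroxy-3-(4-hydroxyphenyl)propanoic acid | O[C@H](Cc1ccc(O)cc1)C(=O)O | intermediate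
3 | benzyl (2R)-3-[4-(benzyloxy)phenyl]-2-hydroxypropanoate | O[C@H](Cc1ccc(OCc2ccccc2)cc1)C(=O)OCc1ccccc1 | intermediate
4 | benzyl (2R)-3-[4-(benzyloxy)phenyl]-2-[(triisopropylsilyl)oxy]propanoate | CC(C)[Si](C(C)C)(C(C)C)O[C@H](Cc1ccc(OCc2ccccc2)cc1)C(=O)OCc1ccccc1 | intermediate
5 | (2R)-3-[4-(benzyloxy)phenyl]-2-[(triisopropylsilyl)oxy]propanal | CC(C)[Si](C(C)C)(C(C)C)O[C@H](Cc1ccc(OCc2ccccc2)cc1)C=O | intermediate
6 | allyltrimethylsilane | C=CC[Si](C)(C)C | starting material
7 | (4S,5R)-6-[4-(benzyloxy)phenyl]-5-[(triisopropylsilyl)oxy]hex-1-en-4-ol | C=CC[C@H](O)[C@H](O[Si](C(C)C)(C(C)C)C(C)C)Cc1ccc(OCc2ccccc2)cc1 | intermediate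
8 | ferulic acid | COc1cc(/C=C/C(=O)O)ccc1O | starting material
9 | benzyl (2E)-3-[4-(benzyloxy)-3-methoxyphenyl]prop-2-enoate | COc1cc(/C=C/C(=O)OCc2ccccc2)ccc1OCc1ccccc1 | intermediate
10 | (2E)-3-[4-(benzyloxy)-3-methoxyphenyl]prop-2-en-1-ol | COc1cc(/C=C/CO)ccc1OCc1ccccc1 | intermediate
11 | (2E)-3-[4-(benzyloxy)-3-methoxyphenyl]prop-2-en-1-yl tert-butyl carbonate | COc1cc(/C=C/COC(=O)OC(C)(C)C)ccc1OCc1ccccc1 | intermediate
12 | lithium (4S,5R)-6-[4-(benzyloxy)phenyl]-5-[(triisopropylsilyl)oxy]hex-1-en-4-olate, ROLi (not isolated) | [Li]O[C@@H](CC=C)[C@H](O[Si](C(C)C)(C(C)C)C(C)C)Cc1ccc(OCc2ccccc2)cc1 | intermediate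
13 | copper (4S,5R)-6-[4-(benzyloxy)phenyl]-5-[(triisopropylsilyl)oxy]hex-1-en-4-olate, ROCu (not isolated) | [Cu]O[C@@H](CC=C)[C@H](O[Si](C(C)C)(C(C)C)C(C)C)Cc1ccc(OCc2ccccc2)cc1 | intermediate
14 | 1-(benzyloxy)-4-[(1S)-1-({(4S,5R)-6-[4-(benzyloxy)phenyl]-5-[(triisopropylsilyl)oxy]hex-1-en-4-yl}oxy)prop-2-en-1-yl]-2-methoxybenzene | COc1cc([C@H](C=C)O[C@@H](CC=C)[C@H](O[Si](C(C)C)(C(C)C)C(C)C)Cc2ccc(OCc3ccccc3)cc2)ccc1OCc1ccccc1 | intermediate
15 | (2S,6S)-6-[4-(benzyloxy)-3-methoxyphenyl]-2-{(1R)-2-[4-(benzyloxy)phenyl]-1-[(triisopropylsilyl)oxy]ethyl}-3,6-dihydro-2H-pyran | COc1cc([C@@H]2C=CC[C@@H]([C@H](O[Si](C(C)C)(C(C)C)C(C)C)Cc3ccc(OCc4ccccc4)cc3)O2)ccc1OCc1ccccc1 | intermediate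
16 | (2S,6S)-2-[4-(benzyloxy)-3-methoxyphenyl]-6-{(1R)-2-[4-(benzyloxy)phenyl]-1-[(triisopropylsilyl)oxy]ethyl}oxan-4-one | COc1cc([C@@H]2CC(=O)C[C@@H]([C@H](O[Si](C(C)C)(C(C)C)C(C)C)Cc3ccc(OCc4ccccc4)cc3)O2)ccc1OCc1ccccc1 | intermediate
17 | (2S,4R,6S)-2-[4-(benzyloxy)-3-methoxyphenyl]-6-{(1R)-2-[4-(benzyloxy)phenyl]-1-[(triisopropylsilyl)oxy]ethyl}oxan-4-ol | COc1cc([C@@H]2C[C@@H](O)C[C@@H]([C@H](O[Si](C(C)C)(C(C)C)C(C)C)Cc3ccc(OCc4ccccc4)cc3)O2)ccc1OCc1ccccc1 | intermediate
18 | (2S,4R,6S)-2-[4-(benzyloxy)-3-methoxyphenyl]-6-{(1R)-2-[4-(benzyloxy)phenyl]-1-hydroxyethyl}oxan-4-ol | COc1cc([C@@H]2C[C@@H](O)C[C@@H]([C@H](O)Cc3ccc(OCc4ccccc4)cc3)O2)ccc1OCc1ccccc1 | intermediate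
19 | (2S,4R,6S)-2-(4-hydroxy-3-methoxyphenyl)-6-[(1R)-1-hydroxy-2-(4-hydroxyphenyl)ethyl]oxan-4-ol | COc1cc([C@@H]2C[C@@H](O)C[C@@H]([C@H](O)Cc3ccc(O)cc3)O2)ccc1O | target

## Step count and least certain steps

Total: 14 steps. Longest linear sequence: 11 steps (steps 1–5 and 9–14, from D-tyrosine).

**Step 10 (key step).** The likely failure is migration of the C1 vinyl double bond towards oxygen: C1–H is benzylic, allylic and α to oxygen, so a ruthenium hydride formed by catalyst decay isomerises it easily, and the resulting enol ether cannot close the six-membered ring. Intermolecular metathesis at the unhindered allyl terminus is the second risk if closure onto the hindered vinyl group is slow. Fallback, from 7 back to 15: the ring is closed before the aryl group is present. Acylation of 7 with acryloyl chloride (Et3N, CH2Cl2) gives (4S,5R)-6-[4-(benzyloxy)phenyl]-5-[(triisopropylsilyl)oxy]hex-1-en-4-yl prop-2-enoate F1. Ring-closing metathesis of this acrylate (second-generation Grubbs catalyst, CH2Cl2, 40 °C) gives the 5,6-dihydro-2H-pyran-2-one F2, which has no isomerisable allylic ether. Reduction with iBu2AlH at −78 °C and acetylation of the aluminium hemiacetal in the same flask (Ac2O, pyridine, DMAP) give the lactol acetate F3. BF3·OEt2 ionises F3 to the ring oxocarbenium ion, and the arylzinc bromide F5, made from 1-(benzyloxy)-4-bromo-2-methoxybenzene F4 with Mg and then ZnBr2, adds at the acetal carbon from the face opposite to the C5 side chain, giving 15.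

**Step 9.** The likely failure is slow capture of the allyliridium intermediate by the hindered secondary alkoxide 13. The branched ether carries an electron-rich aryl group and can then re-ionise, drifting to the linear ether or losing configurational purity at C1; a mismatch between the chiral alkoxide and the catalyst would also lower the selectivity at C1. Fallback, from 11 and 13 back to 14: C1 is set on a small nucleophile and then transferred. The same iridium catalyst with KOSiEt3 converts 11 into the branched (S)-triethylsilyl ether F6; Bu4NF gives (1S)-1-[4-(benzyloxy)-3-methoxyphenyl]prop-2-en-1-ol F7; methyl chloroformate and pyridine give its methyl carbonate F8. RhCl(PPh3)3 modified with P(OMe)3 then couples F8 with 13 with net retention (two inversions), a reaction type that accepts hindered copper alkoxides, and gives 14.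

**Step 11.** The likely failure is slow oxidation of the cyclic disubstituted alkene. This leaves time for PdCl2 acting as a Lewis acid to ionise the allylic, benzylic C1–O bond (epimerisation towards the cis ring, or ring opening) and for acid-promoted retro-oxa-Michael epimerisation of the ketone. Fallback, from 15 back to 16: oxymercuration–demercuration (Hg(OAc)2, THF–H2O; then NaBH4, aq. NaOH) puts the hydroxyl on C3 for the same electronic reason, by a fast stoichiometric addition at room temperature. The alcohol is obtained as 17 and/or its C3 epimer F9, and Dess–Martin periodinane oxidation of either gives 16, from which step 12 sets C3.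

**Step 12.** The likely failure is poor facial selectivity: the axial aryl group at C1 lies on the face from which the axial hydride must come, and part of the ketone may react through the other chair or a twist form. Fallback, from 16 back to 17: the ketone is reduced from the other face to the (4S) alcohol F10, the C3 epimer of 17, LiBH(sec-Bu)3 in THF at −78 °C being the first choice since bulky hydrides avoid the axial path. The centre is then inverted by Mitsunobu esterification (4-nitrobenzoic acid, PPh3, diisopropyl azodicarboxylate) to the 4-nitrobenzoate F11, and methanolysis (K2CO3, MeOH) gives 17.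

**Step 5.** The likely failure is poor facial selectivity in the open transition state (Felkin against anti-Felkin addition), with partial loss of the silyl group to BF3 as a lesser risk. Fallback, from 5 back to 7: reagent control in a closed transition state. Allylboration with the enantiomer of B-allyldiisopinocampheylborane that adds to the Si face of aldehydes (prepared from (−)-B-methoxydiisopinocampheylborane and allylmagnesium bromide; Et2O, −78 °C; then NaOH, H2O2) is matched with the Felkin preference and gives 7 directly; no new compound is formed on the way (F0).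

## Further compounds

F1 | step 10 | (4S,5R)-6-[4-(benzyloxy)phenyl]-5-[(triisopropylsilyl)oxy]hex-1-en-4-yl prop-2-enoate | C=CC(=O)O[C@@H](CC=C)[C@H](O[Si](C(C)C)(C(C)C)C(C)C)Cc1ccc(OCc2ccccc2)cc1
F2 | step 10 | (6S)-6-{(1R)-2-[4-(benzyloxy)phenyl]-1-[(triisopropylsilyl)oxy]ethyl}-5,6-dihydro-2H-pyran-2-one | O=C1C=CC[C@@H]([C@H](O[Si](C(C)C)(C(C)C)C(C)C)Cc2ccc(OCc3ccccc3)cc2)O1
F3 | step 10 | (6S)-6-{(1R)-2-[4-(benzyloxy)phenyl]-1-[(triisopropylsilyl)oxy]ethyl}-5,6-dihydro-2H-pyran-2-yl acetate (both configurations at C2) | CC(=O)OC1C=CC[C@@H]([C@H](O[Si](C(C)C)(C(C)C)C(C)C)Cc2ccc(OCc3ccccc3)cc2)O1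
F4 | step 10 | 1-(benzyloxy)-4-bromo-2-methoxybenzene | COc1cc(Br)ccc1OCc1ccccc1
F5 | step 10 | [4-(benzyloxy)-3-methoxyphenyl]zinc bromide, ArZnBr | COc1cc([Zn]Br)ccc1OCc1ccccc1
F6 | step 9 | {[(1S)-1-[4-(benzyloxy)-3-methoxyphenyl]prop-2-en-1-yl]oxy}triethylsilane | COc1cc([C@H](C=C)O[Si](CC)(CC)CC)ccc1OCc1ccccc1
F7 | step 9 | (1S)-1-[4-(benzyloxy)-3-methoxyphenyl]prop-2-en-1-ol | COc1cc([C@H](C=C)O)ccc1OCc1ccccc1
F8 | step 9 | (1S)-1-[4-(benzyloxy)-3-methoxyphenyl]prop-2-en-1-yl methyl carbonate | COc1cc([C@H](C=C)OC(=O)OC)ccc1OCc1ccccc1
F9 | step 11 | (2S,4S,6S)-2-[4-(benzyloxy)-3-methoxyphenyl]-6-{(1R)-2-[4-(benzyloxy)phenyl]-1-[(triisopropylsilyl)oxy]ethyl}oxan-4-ol | COc1cc([C@@H]2C[C@H](O)C[C@@H]([C@H](O[Si](C(C)C)(C(C)C)C(C)C)Cc3ccc(OCc4ccccc4)cc3)O2)ccc1OCc1ccccc1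
F10 | step 12 | (2S,4S,6S)-2-[4-(benzyloxy)-3-methoxyphenyl]-6-{(1R)-2-[4-(benzyloxy)phenyl]-1-[(triisopropylsilyl)oxy]ethyl}oxan-4-ol | COc1cc([C@@H]2C[C@H](O)C[C@@H]([C@H](O[Si](C(C)C)(C(C)C)C(C)C)Cc3ccc(OCc4ccccc4)cc3)O2)ccc1OCc1ccccc1
F11 | step 12 | (2S,4R,6S)-2-[4-(benzyloxy)-3-methoxyphenyl]-6-{(1R)-2-[4-(benzyloxy)phenyl]-1-[(triisopropylsilyl)oxy]ethyl}oxan-4-yl 4-nitrobenzoate | COc1cc([C@@H]2C[C@@H](OC(=O)c3ccc(cc3)[N+](=O)[O-])C[C@@H]([C@H](O[Si](C(C)C)(C(C)C)C(C)C)Cc3ccc(OCc4ccccc4)cc3)O2)ccc1OCc1ccccc1
F0 | step 5 | none | none
A1 | alternative 1 | 4-{(1R)-1-[(tert-butyldimethylsilyl)oxy]-2-[2-{(2S,3R)-3-(benzyloxy)-4-[4-(benzyloxy)phenyl]-2-hydroxybutyl}-1,3-dithian-2-yl]ethyl}-2-methoxyphenyl 4-methylbenzenesulfonate | COc1cc([C@H](O[Si](C)(C)C(C)(C)C)CC2(C[C@H](O)[C@H](OCc3ccccc3)Cc3ccc(OCc4ccccc4)cc3)SCCCS2)ccc1OS(=O)(=O)c1ccc(C)cc1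
A2 | alternative 1 | 2-methoxy-4-[(2S)-oxiran-2-yl]phenyl 4-methylbenzenesulfonate | COc1cc([C@H]2CO2)ccc1OS(=O)(=O)c1ccc(C)cc1
A3 | alternative 1 | (2S)-2-{(1R)-1-(benzyloxy)-2-[4-(benzyloxy)phenyl]ethyl}oxirane | C1O[C@@H]1[C@H](OCc1ccccc1)Cc1ccc(OCc2ccccc2)cc1
A4 | alternative 1 | 2-(tert-butyldimethylsilyl)-1,3-dithiane | CC(C)(C)[Si](C)(C)C1SCCCS1
A5 | alternative 2 | 4-{(1R)-2-[(5S)-5-{(1R)-1-(benzyloxy)-2-[4-(benzyloxy)phenyl]ethyl}-4,5-dihydro-1,2-oxazol-3-yl]-1-[(tert-butyldimethylsilyl)oxy]ethyl}-2-methoxyphenyl 4-methylbenzenesulfonate | COc1cc([C@H](O[Si](C)(C)C(C)(C)C)CC2=NO[C@H]([C@H](OCc3ccccc3)Cc3ccc(OCc4ccccc4)cc3)C2)ccc1OS(=O)(=O)c1ccc(C)cc1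
A6 | alternative 2 | (3R)-3-[(tert-butyldimethylsilyl)oxy]-3-(3-methoxy-4-{[(4-methylphenyl)sulfonyl]oxy}phenyl)propanenitrile oxide | COc1cc([C@H](O[Si](C)(C)C(C)(C)C)CC#[N+][O-])ccc1OS(=O)(=O)c1ccc(C)cc1
A7 | alternative 2 | 1-(benzyloxy)-4-[(2R)-2-(benzyloxy)but-3-en-1-yl]benzene | C=C[C@H](OCc1ccccc1)Cc1ccc(OCc2ccccc2)cc1
A8 | alternative 3 | (1R)-1-{(2S,4R,6S)-6-[4-(benzyloxy)-3-methoxyphenyl]-4-[(tert-butyldimethylsilyl)oxy]oxan-2-yl}-2-[4-(benzyloxy)phenyl]ethan-1-ol | COc1cc([C@@H]2C[C@@H](O[Si](C)(C)C(C)(C)C)C[C@@H]([C@H](O)Cc3ccc(OCc4ccccc4)cc3)O2)ccc1OCc1ccccc1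
A9 | alternative 3 | (1S,3R)-1-[4-(benzyloxy)-3-methoxyphenyl]-4-{(2R,3R)-3-[4-(benzyloxy)benzyl]oxiran-2-yl}-3-[(tert-butyldimethylsilyl)oxy]butan-1-ol | COc1cc([C@@H](O)C[C@@H](O[Si](C)(C)C(C)(C)C)C[C@H]2O[C@@H]2Cc2ccc(OCc3ccccc3)cc2)ccc1OCc1ccccc1
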